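The hindered orsellinoyl ester is never made by acylation. Ring A (the 2,4-dihydroxy-6-methylbenzoyl ring, primed locants) is grown on a but-2-ynoyl ester already attached to the 4-oxygen of ring B (the heptyl-bearing benzoate ring). The feature used is that the acyl-bearing C1' and the methyl-bearing C6' of ring A are neighbours and are the two alkyne carbons of a but-2-ynoate, while C2'–C5', with oxygen on C2' and C4', is the chain of an acetoacetate. One cycloaddition of a 1-benzyloxy-1,3-bis(silyloxy)diene to the aryl ynoate, with acid-triggered aromatization, forms C1'–C2', C5'–C6' and the whole arene. The precursor is the silyl-capped benzyl 2-heptylresorcylate carrying the but-2-ynoate.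

Key step: step 8

Remark: compounds 4, 5, 6 and 13 are racemic mixtures of stereoisomers (5 and 6 drawn as diketo tautomers) whose stereocentres vanish on aromatization; 11 is a mixture of alkene isomers; the geometry drawn for 12 is immaterial; the target has no stereocentre.

Step 1
Reactants: 1 (E)-dec-2-enoic acid
Product: 2 benzyl (E)-dec-2-enoate
Conditions: BnBr, K2CO3, DMF, rt
Reagents that add atoms: benzyl bromide, BrCc1ccccc1
Why: SN2 O-alkylation of the potassium carboxylate gives the benzyl ester without touching the E-alkene, so that the alkoxide expelled in step 2 is the same as the ester group that must survive there.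

Step 2
Reactants: 2 benzyl (E)-dec-2-enoate; 3 benzyl acetoacetate (benzyl 3-oxobutanoate)
Product: 5 benzyl 6-heptyl-2,4-dioxocyclohexane-1-carboxylate, via Michael adduct 4 (not isolated)
Conditions: NaOCH2Ph (1.0 M in BnOH, 1.1 equiv), toluene, 90 °C; then 1 M HCl
Reagents that add atoms: none
Why: Michael addition of the acetoacetate anion to the β-carbon of the enoate, then intramolecular Claisen (Dieckmann-type) condensation of the acetyl methyl onto the chain ester, is the classical dihydroresorcylate annulation driven by formation of the acidic 1,3-dione salt; the two new stereocentres form uncontrolled as a racemic mixture and are erased in step 3.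

Step 3
Reactants: 5 benzyl 6-heptyl-2,4-dioxocyclohexane-1-carboxylate
Product: 7 benzyl 2-heptyl-4,6-dihydroxybenzoate, via bromodione 6 (not isolated)
Conditions: Br2 (1.0 equiv), DMF, 0 °C, then 70 °C
Reagents that add atoms: none
Why: bromination of the dione enol, HBr-mediated shift of bromine to a carbon with a neighbouring C–H, dehydrobromination and enolization should give the resorcylate (bromination–dehydrobromination aromatization of a dihydroresorcylate), one equivalent of bromine being chosen to avoid nuclear bromination.

Step 4
Reactants: 7 benzyl 2-heptyl-4,6-dihydroxybenzoate; 8 but-2-ynoic acid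
Product: 9 benzyl 4-(but-2-ynoyloxy)-2-heptyl-6-hydroxybenzoate
Conditions: DCC (1.1 equiv), DMAP (5 mol%), CH2Cl2, 0 °C
Reagents that add atoms: none
Why: Steglich esterification should acylate only the free, more acidic 4-hydroxyl because the 6-hydroxyl is tied up in a hydrogen bond to the benzyl ester carbonyl, and low temperature with little DMAP keeps the ynoate from isomerizing to the allenoate.

Step 5
Reactants: 9 benzyl 4-(but-2-ynoyloxy)-2-heptyl-6-hydroxybenzoate
Product: 10 benzyl 4-(but-2-ynoyloxy)-2-heptyl-6-(trimethylsilyloxy)benzoate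
Conditions: BSA (1.5 equiv), MeCN, 40 °C; volatiles removed in vacuo, used crude
Reagents that add atoms: N,O-bis(trimethylsilyl)acetamide, CC(=N[Si](C)(C)C)O[Si](C)(C)C
Why: neutral O-silylation of the chelated phenol caps the only acidic proton that would protonate the diene in step 8, with no amine base that could add to or isomerize the aryl ynoate, and the cap falls off in the acidic work-up of step 8 at no cost in steps.

Step 6
Reactants: 3 benzyl acetoacetate
Product: 11 benzyl 3-(trimethylsilyloxy)but-2-enoate (E/Z mixture)
Conditions: TMSCl, Et3N, hexane, rt; filtration, concentration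
Reagents that add atoms: chlorotrimethylsilane, C[Si](C)(C)Cl
Why: O-silylation of the β-keto ester enol (silyl enol ether formation) is standard, and the alkene geometry has no consequence later.

Step 7
Reactants: 11 benzyl 3-(trimethylsilyloxy)but-2-enoate
Product: 12 (1Z)-1-(benzyloxy)-1,3-bis(trimethylsilyloxy)buta-1,3-diene
Conditions: LiN(i-Pr)2, THF, −78 °C; TMSCl, −78 °C to rt; used without chromatography
Reagents that add atoms: chlorotrimethylsilane, C[Si](C)(C)Cl
Why: γ-deprotonation of the silyl enol ether ester and O-silylation of the dienolate is the standard second stage in making 1-alkoxy-1,3-bis(silyloxy)dienes, and the C1=C2 geometry does not matter because C1 becomes an aromatic carbon.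

Step 8
Reactants: 10 benzyl 4-(but-2-ynoyloxy)-2-heptyl-6-(trimethylsilyloxy)benzoate; 12 (1Z)-1-(benzyloxy)-1,3-bis(trimethylsilyloxy)buta-1,3-diene (3 equiv)
Product: 14 benzyl 4-[(2,4-dihydroxy-6-methylbenzoyl)oxy]-2-heptyl-6-hydroxybenzoate, via cyclohexadiene cycloadduct 13 (not isolated)
Conditions: toluene, 90 °C, sealed tube, Ar; then 1 M HCl, THF, 0 °C to rt
Reagents that add atoms: none
Why: The electron-rich diene 12 (largest HOMO coefficient at its C4 methylene) and the electron-poor aryl ynoate 10 should combine by a normal-demand thermal [4+2] cycloaddition, or by Mukaiyama–Michael addition followed by attack of the resulting allenyl ketene acetal on the silyloxycarbenium carbon, either path forming C5'–C6' and C1'–C2' and giving the cyclohexa-1,4-diene 13 with a mixed benzyl silyl ketal at C2'. The closest known reaction type is the Diels–Alder/aromatization of 1-alkoxy-1,3-bis(silyloxy)- and 1,1-dialkoxy-3-silyloxybuta-1,3-dienes with alkyl but-2-ynoates, propiolates and acetylenedicarboxylates to give resorcylates; the only change is an aryl in place of an alkyl ester, which lowers the LUMO of the dienophile. Ring A is closed by an intermolecular [4+2] annulation of a four-carbon and a two-carbon unit (in the stepwise variant the second bond forms by a 6-(enolexo)-exo-trig closure). No stereocentre survives: the ketal carbon of 13 is racemic and disappears when aqueous acid cleaves the three silyl groups, the ketal expels benzyl alcohol and the resulting dione tautomerizes to the arene; should silanol be lost instead, the C2' benzyl ether that results is removed in step 9. The step needs regioselectivity and chemoselectivity: the polarized alkyne pairs its electrophilic β-carbon with the nucleophilic methylene terminus, which places methyl at C6' and oxygen at C2' and C4', while the silyl cap on ring B and the absence of Lewis acid or free base protect the diene and the aryl ester.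

Step 9
Reactants: 14 benzyl 4-[(2,4-dihydroxy-6-methylbenzoyl)oxy]-2-heptyl-6-hydroxybenzoate
Product: 15 4-[(2,4-dihydroxy-6-methylbenzoyl)oxy]-2-heptyl-6-hydroxybenzoic acid
Conditions: H2 (1 atm), 10% Pd/C, EtOAc, rt
Reagents that add atoms: none
Why: hydrogenolysis of the benzyl ester (and of any benzyl ether left at C2') is neutral and should spare the depside ester and avoid decarboxylation of the β-resorcylic acid.

Compound list
1 | (E)-dec-2-enoic acid | CCCCCCC/C=C/C(=O)O | starting material
2 | benzyl (E)-dec-2-enoate | CCCCCCC/C=C/C(=O)OCc1ccccc1 | intermediate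
3 | benzyl acetoacetate (benzyl 3-oxobutanoate) | CC(=O)CC(=O)OCc1ccccc1 | starting material
4 | dibenzyl 2-acetyl-3-heptylpentanedioate (Michael adduct, stereoisomer mixture, not isolated) | CCCCCCCC(CC(=O)OCc1ccccc1)C(C(C)=O)C(=O)OCc1ccccc1 | intermediate
5 | benzyl 6-heptyl-2,4-dioxocyclohexane-1-carboxylate (racemic, stereoisomer and tautomer mixture) | CCCCCCCC1CC(=O)CC(=O)C1C(=O)OCc1ccccc1 | intermediate
6 | benzyl 3-bromo-6-heptyl-2,4-dioxocyclohexane-1-carboxylate (stereoisomer mixture, not isolated) | CCCCCCCC1CC(=O)C(Br)C(=O)C1C(=O)OCc1ccccc1 | intermediate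
7 | benzyl 2-heptyl-4,6-dihydroxybenzoate | CCCCCCCc1cc(O)cc(O)c1C(=O)OCc1ccccc1 | intermediate
8 | but-2-ynoic acid | CC#CC(=O)O | starting material
9 | benzyl 4-(but-2-ynoyloxy)-2-heptyl-6-hydroxybenzoate | CCCCCCCc1cc(OC(=O)C#CC)cc(O)c1C(=O)OCc1ccccc1 | intermediate
10 | benzyl 4-(but-2-ynoyloxy)-2-heptyl-6-(trimethylsilyloxy)benzoate | CCCCCCCc1cc(OC(=O)C#CC)cc(O[Si](C)(C)C)c1C(=O)OCc1ccccc1 | intermediate
11 | benzyl 3-(trimethylsilyloxy)but-2-enoate (E/Z mixture) | CC(O[Si](C)(C)C)=CC(=O)OCc1ccccc1 | intermediate
12 | (1Z)-1-(benzyloxy)-1,3-bis(trimethylsilyloxy)buta-1,3-diene | C=C(O[Si](C)(C)C)/C=C(/OCc1ccccc1)O[Si](C)(C)C | intermediate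
13 | benzyl 4-({[6-(benzyloxy)-2-methyl-4,6-bis(trimethylsilyloxy)cyclohexa-1,4-dien-1-yl]carbonyl}oxy)-2-heptyl-6-(trimethylsilyloxy)benzoate (racemic, not isolated) | CCCCCCCc1cc(OC(=O)C2=C(C)CC(O[Si](C)(C)C)=CC2(OCc2ccccc2)O[Si](C)(C)C)cc(O[Si](C)(C)C)c1C(=O)OCc1ccccc1 | intermediate
14 | benzyl 4-[(2,4-dihydroxy-6-methylbenzoyl)oxy]-2-heptyl-6-hydroxybenzoate | CCCCCCCc1cc(OC(=O)c2c(C)cc(O)cc2O)cc(O)c1C(=O)OCc1ccccc1 | intermediate
15 | 4-[(2,4-dihydroxy-6-methylbenzoyl)oxy]-2-heptyl-6-hydroxybenzoic acid | CCCCCCCc1cc(OC(=O)c2c(C)cc(O)cc2O)cc(O)c1C(=O)O | target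

Total step count: 9. Longest linear sequence: 7 steps (steps 1, 2, 3, 4, 5, 8, 9); the diene branch (steps 6, 7) joins at step 8.

Steps most likely to fail

Step 8. The cycloaddition may be too slow, so that the diene decomposes on heating. Alternatively, conjugate addition may be followed by expulsion of the ring B phenoxide, which cleaves the ester link instead of closing ring A. The fallback makes the depside bond by conventional acylation and sets out from 7. Commercial 2,4-dihydroxy-6-methylbenzoic acid (Cc1cc(O)cc(O)c1C(=O)O) would be perbenzylated (BnBr, K2CO3, DMF) to benzyl 2,4-bis(benzyloxy)-6-methylbenzoate F1. Saponification (KOH, aqueous DMSO, 80 °C) would give 2,4-bis(benzyloxy)-6-methylbenzoic acid F2. Condensation of F2 with the 4-hydroxyl of 7 by (CF3CO)2O in toluene at rt should give benzyl 4-{[2,4-bis(benzyloxy)-6-methylbenzoyl]oxy}-2-heptyl-6-hydroxybenzoate F3. Hydrogenolysis of its three benzyl groups (H2, Pd/C, EtOAc) comes back to the route at 15.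

Step 3. The electron-rich arene may be brominated further as soon as it forms, or the benzyl ester may be cleaved by the hydrogen bromide generated on heating. The fallback accepts over-bromination and sets out from 5. Exhaustive bromination (Br2, 3 equiv, AcOH, rt) would give benzyl 3,5-dibromo-2-heptyl-4,6-dihydroxybenzoate F4. Hydrogenation (H2, Pd/C, NaOAc, MeOH) would remove both bromines and the benzyl group to give 2-heptyl-4,6-dihydroxybenzoic acid F5; any ester cleavage during bromination is therefore harmless. Selective alkylation of the carboxylate (BnBr, KHCO3, DMF, rt) comes back to the route at 7.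

Step 2. The Michael addition to the β-heptyl enoate may reverse and the Claisen closure may lag, or adventitious hydroxide may cleave the benzyl ester and cause decarboxylation. The fallback uses the malonate–enone version of the same annulation and sets out from 1. Amide coupling (EDC·HCl, MeNHOMe·HCl, Et3N, CH2Cl2) would give (E)-N-methoxy-N-methyldec-2-enamide F6. MeMgBr in THF at 0 °C would give (E)-undec-3-en-2-one F7. Commercial dibenzyl malonate (O=C(CC(=O)OCc1ccccc1)OCc1ccccc1) with NaOCH2Ph in BnOH/toluene at 90 °C should add to the more reactive enone to give dibenzyl 2-(2-oxoundecan-4-yl)propanedioate F8 (not isolated). Claisen condensation of its methyl ketone onto one malonate ester comes back to the route at 5.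

Further compounds
F1 | step 8 | benzyl 2,4-bis(benzyloxy)-6-methylbenzoate | Cc1cc(OCc2ccccc2)cc(OCc2ccccc2)c1C(=O)OCc1ccccc1
F2 | step 8 | 2,4-bis(benzyloxy)-6-methylbenzoic acid | Cc1cc(OCc2ccccc2)cc(OCc2ccccc2)c1C(=O)O
F3 | step 8 | benzyl 4-{[2,4-bis(benzyloxy)-6-methylbenzoyl]oxy}-2-heptyl-6-hydroxybenzoate | CCCCCCCc1cc(OC(=O)c2c(C)cc(OCc3ccccc3)cc2OCc2ccccc2)cc(O)c1C(=O)OCc1ccccc1
F4 | step 3 | benzyl 3,5-dibromo-2-heptyl-4,6-dihydroxybenzoate | CCCCCCCc1c(Br)c(O)c(Br)c(O)c1C(=O)OCc1ccccc1
F5 | step 3 | 2-heptyl-4,6-dihydroxybenzoic acid | CCCCCCCc1cc(O)cc(O)c1C(=O)O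
F6 | step 2 | (E)-N-methoxy-N-methyldec-2-enamide | CCCCCCC/C=C/C(=O)N(C)OC
F7 | step 2 | (E)-undec-3-en-2-one | CCCCCCC/C=C/C(C)=O
F8 | step 2 | dibenzyl 2-(2-oxoundecan-4-yl)propanedioate | CCCCCCCC(CC(C)=O)C(C(=O)OCc1ccccc1)C(=O)OCc1ccccc1
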